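**Retrosynthetic overview**

1. Numbering (thymol type): ring C1 bears C7 (CH2O‑isovaleryl), C3 bears the angeloyloxy oxygen (O3), C4 bears C8; C8 is the fully substituted oxirane carbon (R), C9 the oxirane CH2, C10 the CH2OAc carbon.
2. The plan rests on C8 and its neighbours: C8 joins the benzene ring (at C4) to two oxygenated one‑carbon arms, C9 and C10, so C9–C8–C10 is the skeleton of a 3‑substituted pyruvate with C8 as ketone carbon and C10 as carboxyl carbon.
3. Last disconnections: the O3 angelate (made last, as the Z‑enoate aryl ester is the most fragile group), the O7 isovalerate and the O10 acetate, back to a 2‑aryl glycidate with O3 as allyl ether and O7 as TIPS ether.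
4. Key disconnection: the C4–C8 bond and the C9–O oxirane bond, back to an arylmagnesium chloride and (−)‑8‑phenylmenthyl bromopyruvate; the auxiliary ester fixes C8 and is later reduced to C10.
5. Ring order: the benzene ring is bought (methyl 3‑hydroxy‑4‑iodobenzoate); the oxirane is the only ring made and is closed in the key step.

Key step: step 6

Remark (assumption): the facial sense in step 6 is taken from the behaviour of Grignard reagents toward (−)‑8‑phenylmenthyl glyoxylate and pyruvate (attack on the face of the magnesium‑chelated s‑cis keto ester not covered by the cumyl phenyl ring); should the opposite sense be found, (+)‑8‑phenylmenthol replaces 5 in step 4 and nothing else changes.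

**Route**

Step 1
Reactants: 1 methyl 3‑hydroxy‑4‑iodobenzoate
Product: 2 methyl 3‑(allyloxy)‑4‑iodobenzoate
Conditions: allyl bromide, K2CO3, DMF, 23 °C
Reagents that add atoms: allyl bromide, C=CCBr
Why: Williamson ether synthesis (SN2 alkylation of the phenoxide); the allyl ether is chosen because it is inert to Grignard and hydride reagents and can later be removed by zerovalent palladium under near‑neutral conditions that an aryl oxirane tolerates.

Step 2
Reactants: 2 methyl 3‑(allyloxy)‑4‑iodobenzoate
Product: 3 [3‑(allyloxy)‑4‑iodophenyl]methanol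
Conditions: iBu2AlH (2.5 equiv), CH2Cl2, −78 → 0 °C; aq. KNaC4H4O6
Reagents that add atoms: none
Why: Ester reduction with an aluminium hydride, which converts the methyl benzoate into the benzylic alcohol at low temperature without reducing the aryl C–I bond or the allyl group.

Step 3
Reactants: 3 [3‑(allyloxy)‑4‑iodophenyl]methanol
Product: 4 {[3‑(allyloxy)‑4‑iodobenzyl]oxy}triisopropylsilane
Conditions: iPr3SiCl, imidazole, DMF, 23 °C
Reagents that add atoms: chlorotriisopropylsilane, CC(C)[Si](Cl)(C(C)C)C(C)C
Why: Imidazole‑promoted silylation of a primary alcohol; the TIPS ether withstands the iodine–magnesium exchange, the Grignard addition and iBu2AlH and is removed later by fluoride.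

Step 4
Reactants: 5 (−)‑8‑phenylmenthol; 6 bromopyruvic acid (1.5 equiv)
Product: 7 (−)‑8‑phenylmenthyl 3‑bromo‑2‑oxopropanoate (bromopyruvate of 5)
Conditions: TsOH·H2O (5 mol %), benzene, reflux, Dean–Stark trap
Reagents that add atoms: none
Why: Acid‑catalysed Fischer esterification driven by azeotropic removal of water, the way pyruvates of this hindered secondary alcohol are made; the absence of base avoids enolisation of, or alkylation by, the bromoketone, and the three stereocentres of the auxiliary are untouched.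

Step 5
Reactants: 4 {[3‑(allyloxy)‑4‑iodobenzyl]oxy}triisopropylsilane
Product: 8 {2‑(allyloxy)‑4‑[(triisopropylsilyloxy)methyl]phenyl}magnesium chloride (LiCl complex; titrated THF stock solution for step 6)
Conditions: iPrMgCl·LiCl (1.0 equiv), THF, −15 → 0 °C
Reagents that add atoms: isopropylmagnesium chloride–lithium chloride, CC(C)[Mg]Cl.[Li+].[Cl-]
Why: Iodine–magnesium exchange with the LiCl‑activated isopropyl Grignard reagent, which is fast for an aryl iodide with a coordinating ortho alkoxy group and leaves the allyl and silyl ethers untouched at or below 0 °C.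

Step 6
Reactants: 8 {2‑(allyloxy)‑4‑[(triisopropylsilyloxy)methyl]phenyl}magnesium chloride (1.2 equiv); 7 (−)‑8‑phenylmenthyl 3‑bromo‑2‑oxopropanoate
Product: 10 (−)‑8‑phenylmenthyl (2R)‑2‑{2‑(allyloxy)‑4‑[(triisopropylsilyloxy)methyl]phenyl}oxirane‑2‑carboxylate, via bromohydrin magnesium alkoxide 9 (not isolated)
Conditions: 8 added slowly to 7, THF, −78 °C, 1 h; then DMPU (4 equiv), −78 → 23 °C; aq. NH4Cl
Reagents that add atoms: none
Why: The arylmagnesium chloride adds to the ketone carbonyl of 7, by far the most electrophilic site at −78 °C (the hindered auxiliary ester and the primary C–Br bond react more slowly), which forms the C4–C8 bond and the bromohydrin magnesium alkoxide 9. On warming with DMPU the alkoxide oxygen displaces bromide at C9 in a 3‑exo‑tet closure, which forms the C9–O bond and the oxirane; the closest known reaction type is Grignard addition to an alpha‑halo ketone followed by halohydrin ring closure (Darzens‑type result), joined here to the auxiliary‑controlled addition of Grignard reagents to 8‑phenylmenthyl alpha‑keto esters. C8 is the only new stereocentre and is set by the auxiliary: magnesium chelates the keto and ester carbonyl oxygens in an s‑cis arrangement, the phenyl ring of the cumyl group covers one face, and the aryl group enters from the open face. With CH2Br in the place of H or CH3 this face should give the (2S)‑bromohydrin and hence the (2R)‑glycidate, in which, seen from the aryl group, the oxirane O, C10 and C9 run counterclockwise, as in the target. The step needs facial selectivity at the ketone (secured by the chelate and the shielding phenyl ring) and addition in preference to enolisation or bromine–magnesium exchange (secured by low temperature, the high electrophilicity of the alpha‑keto ester and slow addition of the weakly basic aryl Grignard reagent).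

Step 7
Reactants: 10 (−)‑8‑phenylmenthyl (2R)‑2‑{2‑(allyloxy)‑4‑[(triisopropylsilyloxy)methyl]phenyl}oxirane‑2‑carboxylate
Product: 11 [(2S)‑2‑{2‑(allyloxy)‑4‑[(triisopropylsilyloxy)methyl]phenyl}oxiran‑2‑yl]methanol
Conditions: iBu2AlH (3 equiv), CH2Cl2, −78 → −30 °C; aq. KNaC4H4O6
Reagents that add atoms: none
Why: Ester reduction with iBu2AlH, in which the alpha‑oxygenated ester should be reduced at low temperature much faster than the oxirane is opened; the auxiliary 5 is released for recovery and C8 is not touched (a Payne rearrangement of the product alkoxide would be degenerate and return the same enantiomer; the change of descriptor from R to S reflects only the changed priority of C10).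

Step 8
Reactants: 11 [(2S)‑2‑{2‑(allyloxy)‑4‑[(triisopropylsilyloxy)methyl]phenyl}oxiran‑2‑yl]methanol
Product: 12 [(2R)‑2‑{2‑(allyloxy)‑4‑[(triisopropylsilyloxy)methyl]phenyl}oxiran‑2‑yl]methyl acetate
Conditions: Ac2O, Et3N, DMAP (cat.), CH2Cl2, 0 °C
Reagents that add atoms: acetic anhydride, CC(=O)OC(C)=O
Why: DMAP‑catalysed acylation of the primary alcohol under basic, chloride‑free conditions that do not open the acid‑sensitive aryl oxirane.

Step 9
Reactants: 12 [(2R)‑2‑{2‑(allyloxy)‑4‑[(triisopropylsilyloxy)methyl]phenyl}oxiran‑2‑yl]methyl acetate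
Product: 13 {(2R)‑2‑[2‑(allyloxy)‑4‑(hydroxymethyl)phenyl]oxiran‑2‑yl}methyl acetate
Conditions: Bu4NF, AcOH (1:1), THF, 0 → 23 °C
Reagents that add atoms: none
Why: Fluoride‑induced cleavage of the Si–O bond (desilylation), buffered with acetic acid so that no free alkoxide is present to transfer or cleave the acetate; oxirane, acetate and allyl ether are inert to buffered fluoride.

Step 10
Reactants: 13 {(2R)‑2‑[2‑(allyloxy)‑4‑(hydroxymethyl)phenyl]oxiran‑2‑yl}methyl acetate
Product: 14 {4‑[(2R)‑2‑(acetoxymethyl)oxiran‑2‑yl]‑3‑(allyloxy)phenyl}methyl 3‑methylbutanoate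
Conditions: (iPrCH2CO)2O, Et3N, DMAP (cat.), CH2Cl2, 0 °C
Reagents that add atoms: 3‑methylbutanoic anhydride, CC(C)CC(=O)OC(=O)CC(C)C
Why: DMAP‑catalysed acylation of the primary benzylic alcohol with the anhydride, again without chloride or acid that could open the oxirane.

Step 11
Reactants: 14 {4‑[(2R)‑2‑(acetoxymethyl)oxiran‑2‑yl]‑3‑(allyloxy)phenyl}methyl 3‑methylbutanoate
Product: 15 {4‑[(2R)‑2‑(acetoxymethyl)oxiran‑2‑yl]‑3‑hydroxyphenyl}methyl 3‑methylbutanoate (used at once)
Conditions: Pd(PPh3)4 (5 mol %), morpholine (3 equiv), THF, 23 °C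
Reagents that add atoms: none
Why: Tsuji–Trost‑type deallylation, in which zerovalent palladium ionises the allyl aryl ether to a pi‑allylpalladium phenoxide and morpholine takes up the allyl group; this frees the phenol under near‑neutral conditions that leave both alkyl esters and the oxirane in place.

Step 12
Reactants: 15 {4‑[(2R)‑2‑(acetoxymethyl)oxiran‑2‑yl]‑3‑hydroxyphenyl}methyl 3‑methylbutanoate; 16 angelic acid (1.5 equiv)
Product: 18 2‑[(2R)‑2‑(acetoxymethyl)oxiran‑2‑yl]‑5‑[(3‑methylbutanoyloxy)methyl]phenyl (2Z)‑2‑methylbut‑2‑enoate, via angelic 2,4,6‑trichlorobenzoic anhydride 17 (not isolated)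
Conditions: 16, 2,4,6‑Cl3C6H2COCl, Et3N, toluene, 23 °C; then 15, Et3N, 23 → 40 °C
Reagents that add atoms: none
Why: Yamaguchi esterification, in which the phenoxide attacks the mixed anhydride 17 at the less hindered angeloyl carbonyl; the absence of a nucleophilic catalyst and of strong base should keep the Z double bond from isomerising to the tiglate.

**Compound list**

1 | methyl 3‑hydroxy‑4‑iodobenzoate | COC(=O)c1ccc(I)c(O)c1 | starting material
2 | methyl 3‑(allyloxy)‑4‑iodobenzoate | COC(=O)c1ccc(I)c(OCC=C)c1 | intermediate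
3 | [3‑(allyloxy)‑4‑iodophenyl]methanol | OCc1ccc(I)c(OCC=C)c1 | intermediate
4 | {[3‑(allyloxy)‑4‑iodobenzyl]oxy}triisopropylsilane | CC(C)[Si](OCc1ccc(I)c(OCC=C)c1)(C(C)C)C(C)C | intermediate
5 | (−)‑8‑phenylmenthol, (1R,2S,5R)‑5‑methyl‑2‑(2‑phenylpropan‑2‑yl)cyclohexan‑1‑ol | CC(C)(c1ccccc1)[C@@H]1CC[C@@H](C)C[C@H]1O | starting material
6 | bromopyruvic acid | OC(=O)C(=O)CBr | starting material
7 | (−)‑8‑phenylmenthyl bromopyruvate, (1R,2S,5R)‑5‑methyl‑2‑(2‑phenylpropan‑2‑yl)cyclohexyl 3‑bromo‑2‑oxopropanoate | BrCC(=O)C(=O)O[C@@H]1C[C@H](C)CC[C@H]1C(C)(C)c1ccccc1 | intermediate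
8 | {2‑(allyloxy)‑4‑[(triisopropylsilyloxy)methyl]phenyl}magnesium chloride (LiCl complex in THF) | CC(C)[Si](OCc1ccc([Mg]Cl)c(OCC=C)c1)(C(C)C)C(C)C | intermediate
9 | chloromagnesium alkoxide of (−)‑8‑phenylmenthyl (2S)‑2‑aryl‑3‑bromo‑2‑hydroxypropanoate (aryl as in 8; not isolated) | CC(C)[Si](OCc1ccc([C@](O[Mg]Cl)(C(=O)O[C@@H]2C[C@H](C)CC[C@H]2C(C)(C)c2ccccc2)CBr)c(OCC=C)c1)(C(C)C)C(C)C | intermediate
10 | (−)‑8‑phenylmenthyl (2R)‑2‑{2‑(allyloxy)‑4‑[(triisopropylsilyloxy)methyl]phenyl}oxirane‑2‑carboxylate | CC(C)[Si](OCc1ccc([C@]2(C(=O)O[C@@H]3C[C@H](C)CC[C@H]3C(C)(C)c3ccccc3)CO2)c(OCC=C)c1)(C(C)C)C(C)C | intermediate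
11 | [(2S)‑2‑{2‑(allyloxy)‑4‑[(triisopropylsilyloxy)methyl]phenyl}oxiran‑2‑yl]methanol | CC(C)[Si](OCc1ccc([C@]2(CO)CO2)c(OCC=C)c1)(C(C)C)C(C)C | intermediate
12 | [(2R)‑2‑{2‑(allyloxy)‑4‑[(triisopropylsilyloxy)methyl]phenyl}oxiran‑2‑yl]methyl acetate | CC(C)[Si](OCc1ccc([C@]2(COC(C)=O)CO2)c(OCC=C)c1)(C(C)C)C(C)C | intermediate
13 | {(2R)‑2‑[2‑(allyloxy)‑4‑(hydroxymethyl)phenyl]oxiran‑2‑yl}methyl acetate | OCc1ccc([C@]2(COC(C)=O)CO2)c(OCC=C)c1 | intermediate
14 | {4‑[(2R)‑2‑(acetoxymethyl)oxiran‑2‑yl]‑3‑(allyloxy)phenyl}methyl 3‑methylbutanoate | CC(C)CC(=O)OCc1ccc([C@]2(COC(C)=O)CO2)c(OCC=C)c1 | intermediate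
15 | {4‑[(2R)‑2‑(acetoxymethyl)oxiran‑2‑yl]‑3‑hydroxyphenyl}methyl 3‑methylbutanoate | CC(C)CC(=O)OCc1ccc([C@]2(COC(C)=O)CO2)c(O)c1 | intermediate
16 | angelic acid, (2Z)‑2‑methylbut‑2‑enoic acid | C/C=C(/C)C(=O)O | starting material
17 | angelic 2,4,6‑trichlorobenzoic anhydride (not isolated) | C/C=C(/C)C(=O)OC(=O)c1c(Cl)cc(Cl)cc1Cl | intermediate
18 | CNP0212475.1, 2‑[(2R)‑2‑(acetoxymethyl)oxiran‑2‑yl]‑5‑[(3‑methylbutanoyloxy)methyl]phenyl (2Z)‑2‑methylbut‑2‑enoate | C/C=C(/C)C(=O)Oc1cc(COC(=O)CC(C)C)ccc1[C@]1(COC(C)=O)CO1 | target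

Total step count: 12
Longest linear sequence: 11 steps (steps 1, 2, 3, 5, 6, 7, 8, 9, 10, 11, 12)

**Three steps most likely to fail**

Step 6. What may go wrong:
- loss or reversal of facial selectivity if the CH2Br group or LiCl weakens the magnesium chelate;
- enolisation of the bromoketone or bromine–magnesium exchange in place of carbonyl addition;
- slow closure of the magnesium bromohydrinate, reopening of the oxirane by magnesium halide, or an aryl shift (semipinacol) on warming.

Fallback (reagent control in place of auxiliary control), setting out from 8 and returning at 11: addition of 8 to an excess of diethyl oxalate (THF, −78 °C) should give the aryl glyoxylate, ethyl 2‑oxo‑2‑{2‑(allyloxy)‑4‑[(triisopropylsilyloxy)methyl]phenyl}acetate F1. Wittig methylenation (Ph3P=CH2, THF, 0 °C) should give the atropate, ethyl 2‑{2‑(allyloxy)‑4‑[(triisopropylsilyloxy)methyl]phenyl}prop‑2‑enoate F2. Reduction with iBu2AlH (CH2Cl2, −78 °C) should give the allylic alcohol, 2‑{2‑(allyloxy)‑4‑[(triisopropylsilyloxy)methyl]phenyl}prop‑2‑en‑1‑ol F3. Sharpless asymmetric epoxidation (Ti(OiPr)4 10 mol %, L‑(+)‑diethyl tartrate, tBuOOH, 4 Å molecular sieves, CH2Cl2, −20 °C) then delivers oxygen to the face that gives the (S)‑glycidol, so the route is rejoined at 11 and steps 4, 6 and 7 fall away.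

Step 7. What may go wrong:
- hydride opening of the oxirane at the benzylic C8, or aluminium‑induced rearrangement of the electron‑rich aryl oxirane, while the hindered ester is driven to full reduction;
- a stall at the aldehyde stage.

Fallback (each hydride used only for what it does cleanly), setting out from 10 and returning at 11: iBu2AlH (1.2 equiv, toluene, −78 °C, quench at that temperature) should stop at the epoxy aldehyde, (2R)‑2‑{2‑(allyloxy)‑4‑[(triisopropylsilyloxy)methyl]phenyl}oxirane‑2‑carbaldehyde F4. NaBH4 in MeOH at 0 °C then reduces the aldehyde without touching the oxirane and gives 11.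

Step 11. What may go wrong: once the phenol is freed, its oxygen can push open the neighbouring oxirane at C8 (quinone‑methide‑type opening, helped by base or acid), so that material is lost during deallylation, work‑up or the wait before acylation.

Fallback (the phenol is never set free), setting out from 14 and returning at 18: palladium‑catalysed hydrostannolysis (Pd(PPh3)4 cat., Bu3SnH 1.05 equiv, CH2Cl2, 23 °C) releases propene and should give the tin phenoxide, tributyl{2‑[(2R)‑2‑(acetoxymethyl)oxiran‑2‑yl]‑5‑[(3‑methylbutanoyloxy)methyl]phenoxy}stannane F5, which is not isolated. The preformed mixed anhydride 17 is added to the same flask and acylates the tin phenoxide, which gives the target 18 and replaces steps 11 and 12.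

**Further compounds**

F1 | step 6 | ethyl 2‑oxo‑2‑{2‑(allyloxy)‑4‑[(triisopropylsilyloxy)methyl]phenyl}acetate | CCOC(=O)C(=O)c1ccc(CO[Si](C(C)C)(C(C)C)C(C)C)cc1OCC=C
F2 | step 6 | ethyl 2‑{2‑(allyloxy)‑4‑[(triisopropylsilyloxy)methyl]phenyl}prop‑2‑enoate | C=C(C(=O)OCC)c1ccc(CO[Si](C(C)C)(C(C)C)C(C)C)cc1OCC=C
F3 | step 6 | 2‑{2‑(allyloxy)‑4‑[(triisopropylsilyloxy)methyl]phenyl}prop‑2‑en‑1‑ol | C=C(CO)c1ccc(CO[Si](C(C)C)(C(C)C)C(C)C)cc1OCC=C
F4 | step 7 | (2R)‑2‑{2‑(allyloxy)‑4‑[(triisopropylsilyloxy)methyl]phenyl}oxirane‑2‑carbaldehyde | CC(C)[Si](OCc1ccc([C@]2(C=O)CO2)c(OCC=C)c1)(C(C)C)C(C)C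
F5 | step 11 | tributyl{2‑[(2R)‑2‑(acetoxymethyl)oxiran‑2‑yl]‑5‑[(3‑methylbutanoyloxy)methyl]phenoxy}stannane | CCCC[Sn](CCCC)(CCCC)Oc1cc(COC(=O)CC(C)C)ccc1[C@]1(COC(C)=O)CO1
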